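**Amounts so far.** In this flask, the readings at 6.00 min stand at 29% target and 16% other capture product, and at 8.00 min they stand at 27% and 15%.

| setting | ash | flask |
|---|---|---|
| substrate | 0.050 M | 0.050 M |
| first nucleophile | 0.050 M | 0.0500 M |
| second nucleophile | 0.15 M | 0.150 M |
| remark | the very flask that is asked about, followed so far |  |
| time |  | 40 min |

ash run (percent of the substrate charged)

| time / min | other capture product / % | target / % |
|---|---|---|
| 0.500 | 8 | 13 |
| 1.50 | 12 | 21 |
| 3.00 | 16 | 28 |
| 4.00 | 16 | 29 |
| 6.00 | 16 | 29 |
| 8.00 | 15 | 27 |

(standard deviation of a reading: 1.5 percentage points)

- percentages count the substrate that a species holds: one side product counts as two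
- steps under discussion: substrate + intermediate -> side product; substrate -> intermediate; second nucleophile + intermediate -> other capture product; first nucleophile + intermediate -> target; intermediate -> solvolysis product; target -> over-reaction product

* ratio of other capture product to target at 8.0 s
* ratio of other capture product to target at 40 min
* which of other capture product and target there is more of at 40 min

**Question reversed.** For other capture product to lead at 40 min, target has to fall to its level. Holding other capture product steady at its 6.00 min reading, the first-order decay constant that brings target level with it at 40 min is 0.0175 /min, the crossover constant.

**Reading the slope.** Target reads 29% at 4.00 min and 27% at 8.00 min, a slope of 0.0179 /min, close to the crossover constant. But that drop of 2 percentage points stands against a scatter of 1.5 points on each reading, so the reckoning here calls the lead in this flask open.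

**The forecast.** The forecast gave a ratio of other capture product to target of 0.5 at 8.0 s and 0.63 at 40 min, within 0.52 to 0.95, with target ahead. Its ground: “Over-reaction of the target is therefore undetected, with k at most about 0.015/min”. It thus differs from the open call above.

**The result.** The flask gives ratios of 0.488 at 8.0 s and 1.43 at 40 min, with other capture product ahead, 18.0% against 12.6% target.

    substrate + intermediate → side product (k = 0.120 /M/s)
    substrate → intermediate (k = 0.0140 /s)
    second nucleophile + intermediate → other capture product (k = 4.00 /M/s)
    first nucleophile + intermediate → target (k = 25.0 /M/s)
    intermediate → solvolysis product (k = 1.60 /s)
    target → over-reaction product (k = 4.00 × 10⁻⁴ /s)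

**Crossover again.** The constant of target going to over-reaction product is 0.0240 /min, larger than the crossover constant of 0.0175 /min, and the flask's two products stand level at 25.2 min. A neighbour charged with 0.013 M of substrate stands at a ratio of 0.483 at 8.0 s; the reckoning, started here from that early ratio and time instead of a reading at 6.00 min, gives it a crossover constant of 0.0183 /min, smaller than that loss constant. That neighbour ends at a ratio of 1.27, with 17.6% other capture product against 13.9% target at 40 min.

The runs were generated by integration for substances that don't exist, noise included.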